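The ε-ring (C1'–C6') with its three methyls and the exocyclic C7' is mapped atom for atom onto the ten carbons of (+)-verbenone. The key photochemical 1,3-alkyl shift moves the CMe2 carbon (C1') of the verbenone cyclobutane (C1'–C2'–C3'–C4') from C4' to the enone α-carbon C6', inserting C5' and C6' and so expanding the four-membered ring to the cyclohexene while fixing C6' from the retained bridgehead; the enone carbonyl becomes C7'. Retro-Claisen opening of the derived bicyclic 1,3-diketone frees the ring. The resulting C15 phosphonium salt, a C10 dialdehyde and a triol C15 salt (from actinol by Sharpless epoxidation and Payne rearrangement) are joined by two Wittig reactions.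

Key step: step 1

Remark: carotenoid numbering is used for ring atoms (C1–C6, first chain carbon C7, primed numbers for the ε-end); compounds 1, 12 and 25 are taken to be purchasable.

Step 1
Reactants: 1 (1R,5R)-(+)-verbenone
Product: 2 (1S,5R)-2,7,7-trimethylbicyclo[3.1.1]hept-2-en-6-one (chrysanthenone)
Conditions: hν (350 nm), cyclohexane, 20 °C, degassed, stopped before full conversion
Reagents that add atoms: none
Why: n→π* excitation of the enone triggers a photochemical [1,3]-sigmatropic alkyl shift in which the CMe2 carbon (C1') leaves the γ-carbon (C4') and rebonds to the α-carbon (C6') across the allyl unit C4'–C5'–C6', the enone becoming a β,γ-unsaturated cyclobutanone. The closest known reaction type is the photoisomerisation of bicyclic α,β-enones to β,γ-unsaturated ketones by 1,3-alkyl shift, which is documented for verbenone itself. The new C1'–C6' bond closes the six-membered carbocycle C1'–C6' by suprafacial recombination of the tertiary carbon with the allyl terminus (a 4 to 6 ring expansion) and at once closes the four-membered ketone ring C2'–C1'–C6'–C7'. The only new stereocenter, C6', is controlled by the retained bridgehead C2' (1R in 1), because C1' stays tethered to it and can reach C6' on one face only. The step needs migration of the CMe2 bond in preference to the CH2 bond of the cyclobutane, secured by the tertiary gem-dimethyl carbon, and it needs the primary shift to outrun secondary Norrish α-cleavage of 2 to an achiral dienyl ketene, secured by long-wavelength light that the conjugated enone absorbs but the product hardly does.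

Step 2
Reactants: 2 chrysanthenone
Product: 3 (1S,5S)-2,7,7-trimethylbicyclo[3.1.1]hept-2-ene-4,6-dione
Conditions: CrO3, 3,5-dimethylpyrazole, CH2Cl2, −20 °C
Reagents that add atoms: chromium trioxide, O=[Cr](=O)=O
Why: Chromium trioxide–3,5-dimethylpyrazole allylic oxidation should convert the ring CH2 (C3') next to the trisubstituted alkene into the enone carbonyl, as in the oxidation of α-pinene to verbenone, while the non-nucleophilic medium spares the strained ketone and the bridgehead C–H bonds.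

Step 3
Reactants: 3 (1S,5S)-2,7,7-trimethylbicyclo[3.1.1]hept-2-ene-4,6-dione
Product: 5 methyl (1R)-2,6,6-trimethyl-4-oxocyclohex-2-ene-1-carboxylate, via lithium enolate 4 (not isolated)
Conditions: LiOMe (from MeOH and n-butyllithium, 1.05 equiv), THF, −78 to −40 °C; then AcOH, −78 °C
Reagents that add atoms: lithium methoxide, [Li+].[O-]C
Why: Retro-Claisen cleavage of a non-enolisable 1,3-diketone: methoxide adds to the strained four-membered ketone (C7') and the C7'–C2' bond breaks to the ketone enolate 4, which under aprotic conditions shields the acidic C6'–H until kinetic protonation at C2', so that C6' (R) should be carried over unchanged.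

Step 4
Reactants: 5 methyl (1R)-2,6,6-trimethyl-4-oxocyclohex-2-ene-1-carboxylate
Product: 6 methyl (1R,4R)-4-hydroxy-2,6,6-trimethylcyclohex-2-ene-1-carboxylate
Conditions: LiBH(s-Bu)3, THF, −78 °C; then H2O
Reagents that add atoms: none
Why: 1,2-Reduction of a β,β-disubstituted enone by a bulky borohydride: hydride should attack C3' anti to the pseudoaxial C1' methyl, that is on the face of the pseudoaxial ester, placing the new hydroxyl trans to C7' (3'R), and any cis isomer would be removed by chromatography.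

Step 5
Reactants: 6 methyl (1R,4R)-4-hydroxy-2,6,6-trimethylcyclohex-2-ene-1-carboxylate
Product: 7 methyl (1R,4R)-4-(tert-butyldimethylsilyloxy)-2,6,6-trimethylcyclohex-2-ene-1-carboxylate
Conditions: TBSCl, imidazole, DMF, 20 °C
Reagents that add atoms: tert-butyldimethylsilyl chloride, CC(C)(C)[Si](C)(C)Cl
Why: Standard silylation masks the acid-labile allylic alcohol for the hydride, Grignard and phosphonium-forming steps.

Step 6
Reactants: 7 methyl (1R,4R)-4-(tert-butyldimethylsilyloxy)-2,6,6-trimethylcyclohex-2-ene-1-carboxylate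
Product: 8 (1R,4R)-4-(tert-butyldimethylsilyloxy)-2,6,6-trimethylcyclohex-2-ene-1-carbaldehyde
Conditions: (i-Bu)2AlH (1.1 equiv), CH2Cl2, −78 °C; then aqueous KNaC4H4O6
Reagents that add atoms: none
Why: Partial reduction of the hindered ester at low temperature should stop at the aluminium hemiacetal, which releases the β,γ-unsaturated aldehyde on neutral work-up without epimerising C6'.

Step 7
Reactants: 8 (1R,4R)-4-(tert-butyldimethylsilyloxy)-2,6,6-trimethylcyclohex-2-ene-1-carbaldehyde
Product: 9 (3E)-4-[(1R,4R)-4-(tert-butyldimethylsilyloxy)-2,6,6-trimethylcyclohex-2-en-1-yl]but-3-en-2-one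
Conditions: Ph3P=CHC(O)CH3, toluene, 80 °C
Reagents that add atoms: 1-(triphenylphosphoranylidene)propan-2-one, CC(=O)C=P(c1ccccc1)(c1ccccc1)c1ccccc1
Why: Wittig olefination by a stabilised, nearly non-basic ylide should give the (E)-enone (C7'=C8') and leave the epimerisable C6' untouched.

Step 8
Reactants: 9 (3E)-4-[(1R,4R)-4-(tert-butyldimethylsilyloxy)-2,6,6-trimethylcyclohex-2-en-1-yl]but-3-en-2-one
Product: 10 (1E)-1-[(1R,4R)-4-(tert-butyldimethylsilyloxy)-2,6,6-trimethylcyclohex-2-en-1-yl]-3-methylpenta-1,4-dien-3-ol (both C3 epimers)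
Conditions: CH2=CHMgBr, THF, −78 to 0 °C; then aqueous NH4Cl
Reagents that add atoms: vinylmagnesium bromide, C=C[Mg]Br
Why: 1,2-Addition of the vinyl Grignard reagent to the enone carbonyl gives the tertiary bis-allylic alcohol, whose new stereocenter is erased in the next step.

Step 9
Reactants: 10 (1E)-1-[(1R,4R)-4-(tert-butyldimethylsilyloxy)-2,6,6-trimethylcyclohex-2-en-1-yl]-3-methylpenta-1,4-dien-3-ol
Product: 11 [(2E,4E)-5-[(1R,4R)-4-(tert-butyldimethylsilyloxy)-2,6,6-trimethylcyclohex-2-en-1-yl]-3-methylpenta-2,4-dien-1-yl]triphenylphosphonium bromide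
Conditions: PPh3·HBr (1.0 equiv), CH2Cl2, 0 to 20 °C
Reagents that add atoms: triphenylphosphine hydrobromide, [Br-].[PH+](c1ccccc1)(c1ccccc1)c1ccccc1
Why: Ionisation of the tertiary bis-allylic alcohol to a pentadienyl cation and capture by triphenylphosphine at the primary terminus (allylic transposition) should give the conjugated (E,E)-C15 salt, the mild acid in an aprotic solvent sparing the allylic silyl ether.

Step 10
Reactants: 12 (4R,6R)-4-hydroxy-2,2,6-trimethylcyclohexan-1-one (actinol)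
Product: 13 (4R,6R)-4-(tert-butyldimethylsilyloxy)-2,2,6-trimethylcyclohexan-1-one
Conditions: TBSCl, imidazole, DMF, 20 °C
Reagents that add atoms: tert-butyldimethylsilyl chloride, CC(C)(C)[Si](C)(C)Cl
Why: Standard silylation protects the C3 hydroxyl (the future 3S center) through the enolate and organometallic steps.

Step 11
Reactants: 13 (4R,6R)-4-(tert-butyldimethylsilyloxy)-2,2,6-trimethylcyclohexan-1-one
Product: 15 (4R)-4-(tert-butyldimethylsilyloxy)-2,6,6-trimethylcyclohex-1-en-1-yl trifluoromethanesulfonate, via lithium enolate 14 (not isolated)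
Conditions: LiN(i-Pr)2, THF, −78 °C; PhNTf2, −78 to 20 °C; then H2O
Reagents that add atoms: N-phenylbis(trifluoromethanesulfonimide), O=S(=O)(N(c1ccccc1)S(=O)(=O)C(F)(F)F)C(F)(F)F
Why: The ketone can enolise only towards C5, so the enolate is regiodefined and is O-sulfonylated to the tetrasubstituted vinyl triflate, erasing the C5 center and leaving C3 untouched.

Step 12
Reactants: 15 (4R)-4-(tert-butyldimethylsilyloxy)-2,6,6-trimethylcyclohex-1-en-1-yl trifluoromethanesulfonate
Product: 16 methyl (4R)-4-(tert-butyldimethylsilyloxy)-2,6,6-trimethylcyclohex-1-ene-1-carboxylate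
Conditions: Pd(OAc)2 (cat.), PPh3, Et3N, CO (1 atm), MeOH/DMF, 60 °C
Reagents that add atoms: carbon monoxide, [C-]#[O+]; methanol, CO
Why: Palladium-catalysed alkoxycarbonylation (oxidative addition of zerovalent palladium to the vinyl triflate, CO insertion, methanolysis) installs C7 as the conjugated ester.

Step 13
Reactants: 16 methyl (4R)-4-(tert-butyldimethylsilyloxy)-2,6,6-trimethylcyclohex-1-ene-1-carboxylate
Product: 17 [(4R)-4-(tert-butyldimethylsilyloxy)-2,6,6-trimethylcyclohex-1-en-1-yl]methanol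
Conditions: (i-Bu)2AlH (2.5 equiv), CH2Cl2, −78 to 0 °C; then aqueous KNaC4H4O6
Reagents that add atoms: none
Why: Hydride reduction of the unsaturated ester gives the allylic alcohol that the asymmetric epoxidation needs as its handle.

Step 14
Reactants: 17 [(4R)-4-(tert-butyldimethylsilyloxy)-2,6,6-trimethylcyclohex-1-en-1-yl]methanol
Product: 18 [(1S,4S,6S)-4-(tert-butyldimethylsilyloxy)-2,2,6-trimethyl-7-oxabicyclo[4.1.0]heptan-1-yl]methanol (epoxide oxygen cis to the silyloxy group)
Conditions: Ti(O-i-Pr)4, L-(+)-diethyl tartrate, t-BuOOH, 4 Å molecular sieves, CH2Cl2, −20 °C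
Reagents that add atoms: tert-butyl hydroperoxide, CC(C)(C)OO
Why: Sharpless asymmetric epoxidation, in which the L-(+)-tartrate complex should deliver oxygen to the alkene face cis to the C3 silyloxy group under reagent control, sets C5 and C6 as the syn-epoxide.

Step 15
Reactants: 18 [(1S,4S,6S)-4-(tert-butyldimethylsilyloxy)-2,2,6-trimethyl-7-oxabicyclo[4.1.0]heptan-1-yl]methanol
Product: 20 (1R,2S,4S)-4-(tert-butyldimethylsilyloxy)-1-(hydroxymethyl)-2,6,6-trimethylcyclohexane-1,2-diol, via spiro-epoxide alkoxide 19 (not isolated)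
Conditions: NaOH (0.5 M), t-BuOH/H2O, 70 °C
Reagents that add atoms: water, O
Why: Payne rearrangement followed by opening: the primary alkoxide displaces the epoxide oxygen at C6 with inversion to give 19 and hydroxide then opens 19 at the primary C7, so that C6 is inverted and C5 retained, which fixes the trans-5,6-diol with the C5 hydroxyl cis to the C3 oxygen.

Step 16
Reactants: 20 (1R,2S,4S)-4-(tert-butyldimethylsilyloxy)-1-(hydroxymethyl)-2,6,6-trimethylcyclohexane-1,2-diol
Product: 22 (3E)-4-[(1S,2S,4S)-4-(tert-butyldimethylsilyloxy)-1,2-dihydroxy-2,6,6-trimethylcyclohexyl]but-3-en-2-one, via hydroxy aldehyde 21 (not isolated)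
Conditions: SO3·pyridine, DMSO, i-Pr2NEt, CH2Cl2, 0 °C; then Ph3P=CHC(O)CH3, 40 °C
Reagents that add atoms: 1-(triphenylphosphoranylidene)propan-2-one, CC(=O)C=P(c1ccccc1)(c1ccccc1)c1ccccc1
Why: Parikh–Doering oxidation touches only the primary alcohol (no glycol cleavage, tertiary hydroxyls inert) and the non-enolisable α-hydroxy aldehyde is trapped in the same pot by Wittig olefination with the stabilised ylide to the (E)-enone.

Step 17
Reactants: 22 (3E)-4-[(1S,2S,4S)-4-(tert-butyldimethylsilyloxy)-1,2-dihydroxy-2,6,6-trimethylcyclohexyl]but-3-en-2-one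
Product: 23 (1S,2S,4S)-4-(tert-butyldimethylsilyloxy)-1-[(1E)-3-hydroxy-3-methylpenta-1,4-dien-1-yl]-2,6,6-trimethylcyclohexane-1,2-diol (both epimers at the new carbinol)
Conditions: CH2=CHMgBr (4 equiv), THF, −78 to 0 °C; then aqueous NH4Cl
Reagents that add atoms: vinylmagnesium bromide, C=C[Mg]Br
Why: After deprotonation of the two tertiary hydroxyls the Grignard reagent adds 1,2 to the enone carbonyl to give the tertiary bis-allylic alcohol.

Step 18
Reactants: 23 (1S,2S,4S)-4-(tert-butyldimethylsilyloxy)-1-[(1E)-3-hydroxy-3-methylpenta-1,4-dien-1-yl]-2,6,6-trimethylcyclohexane-1,2-diol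
Product: 24 [(2E,4E)-5-[(1S,2S,4S)-4-(tert-butyldimethylsilyloxy)-1,2-dihydroxy-2,6,6-trimethylcyclohexyl]-3-methylpenta-2,4-dien-1-yl]triphenylphosphonium bromide
Conditions: PPh3·HBr (1.0 equiv), CH2Cl2, 0 to 20 °C
Reagents that add atoms: triphenylphosphine hydrobromide, [Br-].[PH+](c1ccccc1)(c1ccccc1)c1ccccc1
Why: The C9 carbinol, being tertiary and bis-allylic, should ionise far more readily than the C6 hydroxyl (which is flanked by the C5 hydroxyl), and triphenylphosphine captures the cation at C11 with allylic transposition to the (E,E)-salt.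

Step 19
Reactants: 11 [(2E,4E)-5-[(1R,4R)-4-(tert-butyldimethylsilyloxy)-2,6,6-trimethylcyclohex-2-en-1-yl]-3-methylpenta-2,4-dien-1-yl]triphenylphosphonium bromide, 25 (2E,4E,6E)-2,7-dimethylocta-2,4,6-trienedial
Product: 27 (2E,4E,6E,8E,10E,12E)-13-[(1R,4R)-4-(tert-butyldimethylsilyloxy)-2,6,6-trimethylcyclohex-2-en-1-yl]-2,7,11-trimethyltrideca-2,4,6,8,10,12-hexaenal, via phosphorus ylide 26 (not isolated)
Conditions: NaOMe, MeOH/CH2Cl2, 0 to 20 °C, 25 in threefold excess; then reflux in EtOAc
Reagents that add atoms: none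
Why: Wittig reaction of the semi-stabilised ylide with an excess of the symmetrical dialdehyde should stop at mono-olefination, and heating equilibrates the new C11'=C12' bond to E.

Step 20
Reactants: 24 [(2E,4E)-5-[(1S,2S,4S)-4-(tert-butyldimethylsilyloxy)-1,2-dihydroxy-2,6,6-trimethylcyclohexyl]-3-methylpenta-2,4-dien-1-yl]triphenylphosphonium bromide, 27 (2E,4E,6E,8E,10E,12E)-13-[(1R,4R)-4-(tert-butyldimethylsilyloxy)-2,6,6-trimethylcyclohex-2-en-1-yl]-2,7,11-trimethyltrideca-2,4,6,8,10,12-hexaenal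
Product: 29 (3S,5S,6S,3'R,6'R)-3,3'-bis(tert-butyldimethylsilyloxy)-5,6-dihydro-β,ε-carotene-5,6-diol (all-E), via phosphorus ylide 28 (not isolated)
Conditions: NaOMe, MeOH/CH2Cl2, 0 to 20 °C; then reflux in EtOH
Reagents that add atoms: none
Why: The second Wittig reaction forms the C11=C12 bond and completes the C40 polyene, the free tertiary hydroxyls being tolerated by the methoxide base and the thermal treatment converting the 11Z isomer into the all-E chain.

Step 21
Reactants: 29 (3S,5S,6S,3'R,6'R)-3,3'-bis(tert-butyldimethylsilyloxy)-5,6-dihydro-β,ε-carotene-5,6-diol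
Product: 30 (3S,5S,6S,3'R,6'R)-5,6-dihydro-β,ε-carotene-3,5,6,3'-tetrol (CNP0219917.1)
Conditions: Bu4NF, THF, 0 to 20 °C, dark, argon
Reagents that add atoms: none
Why: Fluoride cleaves both silyl ethers under non-acidic conditions, which protects the acid-labile allylic C3' alcohol and the tertiary allylic C6 alcohol of the polyene.

Compound list
1 | (1R,5R)-(+)-verbenone, (1R,5R)-4,6,6-trimethylbicyclo[3.1.1]hept-3-en-2-one | CC1=CC(=O)[C@@H]2C[C@H]1C2(C)C | starting material
2 | (1S,5R)-2,7,7-trimethylbicyclo[3.1.1]hept-2-en-6-one (chrysanthenone) | CC1=CC[C@H]2C(=O)[C@@H]1C2(C)C | intermediate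
3 | (1S,5S)-2,7,7-trimethylbicyclo[3.1.1]hept-2-ene-4,6-dione | CC1=CC(=O)[C@H]2C(=O)[C@@H]1C2(C)C | intermediate
4 | lithium enolate of 5 (C2'=C3' enolate, cross-conjugated) | [Li+].COC(=O)[C@H]1C(C)=CC([O-])=CC1(C)C | intermediate
5 | methyl (1R)-2,6,6-trimethyl-4-oxocyclohex-2-ene-1-carboxylate | COC(=O)[C@H]1C(C)=CC(=O)CC1(C)C | intermediate
6 | methyl (1R,4R)-4-hydroxy-2,6,6-trimethylcyclohex-2-ene-1-carboxylate (hydroxyl trans to ester) | COC(=O)[C@H]1C(C)=C[C@H](O)CC1(C)C | intermediate
7 | methyl (1R,4R)-4-(tert-butyldimethylsilyloxy)-2,6,6-trimethylcyclohex-2-ene-1-carboxylate | COC(=O)[C@H]1C(C)=C[C@H](O[Si](C)(C)C(C)(C)C)CC1(C)C | intermediate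
8 | (1R,4R)-4-(tert-butyldimethylsilyloxy)-2,6,6-trimethylcyclohex-2-ene-1-carbaldehyde | O=C[C@H]1C(C)=C[C@H](O[Si](C)(C)C(C)(C)C)CC1(C)C | intermediate
9 | (3E)-4-[(1R,4R)-4-(tert-butyldimethylsilyloxy)-2,6,6-trimethylcyclohex-2-en-1-yl]but-3-en-2-one | CC(=O)/C=C/[C@H]1C(C)=C[C@H](O[Si](C)(C)C(C)(C)C)CC1(C)C | intermediate
10 | (1E)-1-[(1R,4R)-4-(tert-butyldimethylsilyloxy)-2,6,6-trimethylcyclohex-2-en-1-yl]-3-methylpenta-1,4-dien-3-ol (C3 epimers) | C=CC(C)(O)/C=C/[C@H]1C(C)=C[C@H](O[Si](C)(C)C(C)(C)C)CC1(C)C | intermediate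
11 | [(2E,4E)-5-[(1R,4R)-4-(tert-butyldimethylsilyloxy)-2,6,6-trimethylcyclohex-2-en-1-yl]-3-methylpenta-2,4-dien-1-yl]triphenylphosphonium bromide | [Br-].c1ccccc1[P+](c1ccccc1)(c1ccccc1)C/C=C(C)/C=C/[C@H]1C(C)=C[C@H](O[Si](C)(C)C(C)(C)C)CC1(C)C | intermediate
12 | (4R,6R)-4-hydroxy-2,2,6-trimethylcyclohexan-1-one (actinol) | C[C@@H]1C[C@@H](O)CC(C)(C)C1=O | starting material
13 | (4R,6R)-4-(tert-butyldimethylsilyloxy)-2,2,6-trimethylcyclohexan-1-one | C[C@@H]1C[C@@H](O[Si](C)(C)C(C)(C)C)CC(C)(C)C1=O | intermediate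
14 | lithium enolate of 13 (C5=C6) | [Li+].CC1=C([O-])C(C)(C)C[C@H](O[Si](C)(C)C(C)(C)C)C1 | intermediate
15 | (4R)-4-(tert-butyldimethylsilyloxy)-2,6,6-trimethylcyclohex-1-en-1-yl trifluoromethanesulfonate | CC1=C(OS(=O)(=O)C(F)(F)F)C(C)(C)C[C@H](O[Si](C)(C)C(C)(C)C)C1 | intermediate
16 | methyl (4R)-4-(tert-butyldimethylsilyloxy)-2,6,6-trimethylcyclohex-1-ene-1-carboxylate | COC(=O)C1=C(C)C[C@@H](O[Si](C)(C)C(C)(C)C)CC1(C)C | intermediate
17 | [(4R)-4-(tert-butyldimethylsilyloxy)-2,6,6-trimethylcyclohex-1-en-1-yl]methanol | OCC1=C(C)C[C@@H](O[Si](C)(C)C(C)(C)C)CC1(C)C | intermediate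
18 | [(1S,4S,6S)-4-(tert-butyldimethylsilyloxy)-2,2,6-trimethyl-7-oxabicyclo[4.1.0]heptan-1-yl]methanol (syn-epoxide) | OC[C@]12O[C@@]1(C)C[C@@H](O[Si](C)(C)C(C)(C)C)CC2(C)C | intermediate
19 | sodium 6-(tert-butyldimethylsilyloxy)-4,8,8-trimethyl-1-oxaspiro[2.5]octan-4-olate (Payne epoxide; oxirane oxygen trans to the C4 oxide, C4 oxide cis to the silyloxy group) | [Na+].C[C@]1([O-])C[C@@H](O[Si](C)(C)C(C)(C)C)CC(C)(C)[C@@]12CO2 | intermediate
20 | (1R,2S,4S)-4-(tert-butyldimethylsilyloxy)-1-(hydroxymethyl)-2,6,6-trimethylcyclohexane-1,2-diol | OC[C@]1(O)C(C)(C)C[C@H](O[Si](C)(C)C(C)(C)C)C[C@]1(C)O | intermediate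
21 | (1S,2S,4S)-4-(tert-butyldimethylsilyloxy)-1,2-dihydroxy-2,6,6-trimethylcyclohexane-1-carbaldehyde | O=C[C@]1(O)C(C)(C)C[C@H](O[Si](C)(C)C(C)(C)C)C[C@]1(C)O | intermediate
22 | (3E)-4-[(1S,2S,4S)-4-(tert-butyldimethylsilyloxy)-1,2-dihydroxy-2,6,6-trimethylcyclohexyl]but-3-en-2-one | CC(=O)/C=C/[C@]1(O)C(C)(C)C[C@H](O[Si](C)(C)C(C)(C)C)C[C@]1(C)O | intermediate
23 | (1S,2S,4S)-4-(tert-butyldimethylsilyloxy)-1-[(1E)-3-hydroxy-3-methylpenta-1,4-dien-1-yl]-2,6,6-trimethylcyclohexane-1,2-diol (carbinol epimers) | C=CC(C)(O)/C=C/[C@]1(O)C(C)(C)C[C@H](O[Si](C)(C)C(C)(C)C)C[C@]1(C)O | intermediate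
24 | [(2E,4E)-5-[(1S,2S,4S)-4-(tert-butyldimethylsilyloxy)-1,2-dihydroxy-2,6,6-trimethylcyclohexyl]-3-methylpenta-2,4-dien-1-yl]triphenylphosphonium bromide | [Br-].c1ccccc1[P+](c1ccccc1)(c1ccccc1)C/C=C(C)/C=C/[C@]1(O)C(C)(C)C[C@H](O[Si](C)(C)C(C)(C)C)C[C@]1(C)O | intermediate
25 | (2E,4E,6E)-2,7-dimethylocta-2,4,6-trienedial | O=C/C(C)=C/C=C/C=C(C)/C=O | starting material
26 | ylide of 11 | c1ccccc1P(c1ccccc1)(c1ccccc1)=C/C=C(C)/C=C/[C@H]1C(C)=C[C@H](O[Si](C)(C)C(C)(C)C)CC1(C)C | intermediate
27 | (2E,4E,6E,8E,10E,12E)-13-[(1R,4R)-4-(tert-butyldimethylsilyloxy)-2,6,6-trimethylcyclohex-2-en-1-yl]-2,7,11-trimethyltrideca-2,4,6,8,10,12-hexaenal | O=C/C(C)=C/C=C/C=C(C)/C=C/C=C(C)/C=C/[C@H]1C(C)=C[C@H](O[Si](C)(C)C(C)(C)C)CC1(C)C | intermediate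
28 | ylide of 24 | c1ccccc1P(c1ccccc1)(c1ccccc1)=C/C=C(C)/C=C/[C@]1(O)C(C)(C)C[C@H](O[Si](C)(C)C(C)(C)C)C[C@]1(C)O | intermediate
29 | (3S,5S,6S,3'R,6'R)-3,3'-bis(tert-butyldimethylsilyloxy)-5,6-dihydro-β,ε-carotene-5,6-diol | CC1=C[C@H](O[Si](C)(C)C(C)(C)C)CC(C)(C)[C@H]1/C=C/C(C)=C/C=C/C(C)=C/C=C/C=C(C)/C=C/C=C(C)/C=C/[C@]1(O)C(C)(C)C[C@H](O[Si](C)(C)C(C)(C)C)C[C@]1(C)O | intermediate
30 | (3S,5S,6S,3'R,6'R)-5,6-dihydro-β,ε-carotene-3,5,6,3'-tetrol | CC1=C[C@H](O)CC(C)(C)[C@H]1/C=C/C(C)=C/C=C/C(C)=C/C=C/C=C(C)/C=C/C=C(C)/C=C/[C@]1(O)C(C)(C)C[C@H](O)C[C@]1(C)O | target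

Total step count: 21. Longest linear sequence: 12 steps (steps 1–9, then 19–21); the second branch (steps 10–18) joins at step 20.

Steps most likely to fail

Step 3. The tetrahedral methoxide adduct may fragment in the vinylogous sense, breaking C6'–C7' towards the extended dienolate and leaving the ester on C2'. Separately, C6' may epimerise by γ-deprotonation once 5 has been protonated while base is still present. The fallback sets out from 3 and returns at 5. The enone alkene would first be hydrogenated (H2, Pd/C, EtOAc; hydrogen enters anti to the gem-dimethyl bridge) to 2,7,7-trimethylbicyclo[3.1.1]heptane-4,6-dione F1, in which only the simple retro-Claisen path exists. LiOMe in THF followed by AcOH would then give methyl (1S,2R)-2,6,6-trimethyl-4-oxocyclohexane-1-carboxylate F2, whose C6' hydrogen is no longer vinylogously acidic. Kinetic enolisation at the less hindered C4' (LiN(i-Pr)2, Me3SiCl, THF, −78 °C) would give methyl (1S,2R)-2,6,6-trimethyl-4-(trimethylsilyloxy)cyclohex-3-ene-1-carboxylate F3. Saegusa–Ito dehydrogenation (Pd(OAc)2, MeCN, 20 °C) would restore the C4'=C5' alkene and deliver 5.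

Step 15. Attack of hydroxide on the neopentyl-type CH2 of the Payne epoxide 19 may be too slow, so that loss of the silyl ether or oxetane formation by the neighbouring tertiary alkoxide takes over. The fallback sets out from 18 and returns at 20. Carbamoylation (PhNCO, Et3N, CH2Cl2) would give [(1S,4S,6S)-4-(tert-butyldimethylsilyloxy)-2,2,6-trimethyl-7-oxabicyclo[4.1.0]heptan-1-yl]methyl N-phenylcarbamate F4. BF3·OEt2 in CH2Cl2 at −20 °C would then drive intramolecular attack of the carbamate carbonyl oxygen at C6 with inversion, and mild aqueous acid work-up would hydrolyse the iminocarbonate to 8-(tert-butyldimethylsilyloxy)-6-hydroxy-6,10,10-trimethyl-1,3-dioxaspiro[4.5]decan-2-one F5 (C6 oxygen trans and C5 hydroxyl cis to the silyloxy group). Methanolysis (NaOMe, MeOH, 0 °C) would free triol 20.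

Step 1. Secondary photolysis of 2 (α-cleavage to an achiral dienyl ketene that recloses thermally) may erode the enantiomeric purity that the shift itself transfers. The fallback sets out from 6 and returns at 6, replacing reliance on complete chirality transfer by a resolution through diastereomers. The scalemic alcohol would be esterified with (S)-2-methoxy-2-phenylacetic acid (DCC, DMAP, CH2Cl2) to methyl (1R,4R)-4-[(2S)-2-methoxy-2-phenylacetoxy]-2,6,6-trimethylcyclohex-2-ene-1-carboxylate F6. F6 would be freed from the diastereomer derived from the minor enantiomer by chromatography or crystallisation and methanolysed (K2CO3, MeOH, 0 °C) back to enantiopure 6.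

Further compounds
F1 | step 3 | 2,7,7-trimethylbicyclo[3.1.1]heptane-4,6-dione (C2 methyl on the side of the gem-dimethyl bridge, bridgeheads as in 3) | C[C@@H]1CC(=O)[C@H]2C(=O)[C@@H]1C2(C)C
F2 | step 3 | methyl (1S,2R)-2,6,6-trimethyl-4-oxocyclohexane-1-carboxylate (C2 methyl trans to the ester) | COC(=O)[C@H]1[C@H](C)CC(=O)CC1(C)C
F3 | step 3 | methyl (1S,2R)-2,6,6-trimethyl-4-(trimethylsilyloxy)cyclohex-3-ene-1-carboxylate | COC(=O)[C@H]1[C@H](C)C=C(O[Si](C)(C)C)CC1(C)C
F4 | step 15 | [(1S,4S,6S)-4-(tert-butyldimethylsilyloxy)-2,2,6-trimethyl-7-oxabicyclo[4.1.0]heptan-1-yl]methyl N-phenylcarbamate | O=C(Nc1ccccc1)OC[C@]12O[C@@]1(C)C[C@@H](O[Si](C)(C)C(C)(C)C)CC2(C)C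
F5 | step 15 | 8-(tert-butyldimethylsilyloxy)-6-hydroxy-6,10,10-trimethyl-1,3-dioxaspiro[4.5]decan-2-one (configuration of 20) | O=C1OC[C@]2(O1)C(C)(C)C[C@H](O[Si](C)(C)C(C)(C)C)C[C@]2(C)O
F6 | step 1 | methyl (1R,4R)-4-[(2S)-2-methoxy-2-phenylacetoxy]-2,6,6-trimethylcyclohex-2-ene-1-carboxylate | COC(=O)[C@H]1C(C)=C[C@H](OC(=O)[C@@H](OC)c2ccccc2)CC1(C)C
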